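The constants were chosen freely; what happens was integrated by code.

A link could not form in this flask before a solid second end group had dissolved. So I asked how much the solid could deliver by the reading time.

first end groups 0.50 M; solid second end groups 0.950 equiv; time 20 h

- links at 20 h, in percent of the first end groups charged
- the change that raises the amount of links at 20 h, in percent of the first end groups charged most ("none" if none brings more than 2 percentage points) (alpha / gamma / none)
- amount of links at 20 h, in percent of the first end groups charged, after gamma

- alpha: doubling the dissolution coefficient of step 2, all else as stated
- gamma: doubling the solubility in step 2, all else as stated

- what is said of released group includes idle adduct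
- solid second end groups is a solid; its amount is given per volume of the solution
- at the start none of the solid second end groups is in solution
- run time (flask): 20 h

I turned the question round. For the opposite outcome, a solution near saturation, dissolved second end groups would have to leave more slowly than they arrived. The link-forming rate constant times c(first end groups) would then have to lie below the dissolution coefficient. At the start it was 2.05 h⁻¹ against 0.060 h⁻¹, or 34.2 times that coefficient. So I took dissolution as the rate-limiting step.

Dissolution coefficient times solubility times time, over the charged c(first end groups), gave 38.4 %. I called this the supply ceiling: what dissolution can deliver by the reading time into a solution kept empty, as a share of the first end groups charged.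

The solution was not empty. By my reckoning it stood at a fraction of saturation: the dissolution coefficient over that coefficient plus the link-forming rate constant times c(first end groups). I replaced the falling curve of c(first end groups) by its midpoint, 0.404 M. That gave a fraction of 3.50 % and links of 37.1 %. The starting value would have given 2.84 %, so the choice moved my figure by 0.25 percentage points.

Both changes doubled the ceiling. By the same reckoning gamma gave 73.3 %. Alpha raised the fraction and gave 70.1 %, less than gamma.

The forecast said 35.4 % (range 34.5 % to 36.5 %), gamma, and 66.5 % (range 63 % to 69 %), on the ground that “the second end groups are consumed as fast as they dissolve”. My 37.1 % stood above its 35.4 %, and my 73.3 % above its 66.5 %.

The simulation gave 35.6 %, then gamma with a gain of 32 points against 30 points for alpha, and 67.7 % after gamma.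

    first end groups + second end groups → links + released group (k1 = 4.1 L mol⁻¹ h⁻¹)
    solid second end groups ⇌ second end groups, rate k2*(cs2 - [second end groups]) while solid is left; crystals form when [second end groups] > cs2 (cs2 = 0.16 M, k2 = 0.060 h⁻¹)
    first end groups + released group ⇌ idle adduct, settled at all times (K3 = 0.57 L mol⁻¹)

This flask ended 2.8 points under its ceiling of 38.4 %. The low solubility of second end groups, which also sets how fast they dissolve, was the main reason for the low amount of links: with it taken away, this flask reached 93.9 % of links instead of 35.6 %. The neighbour charged with 1.2 M of first end groups had a ceiling of 16.0 %, and it gave 15.6 %.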